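**Compound numbering used throughout:** 1 acetosyringone, 2 its benzyl ether, 3 the bromoketone, 4 syringic acid, 5 benzyl syringate, 6 the aryloxy ketone, 7 formaldehyde, 8 the racemic hydroxy ketone, 9 its mesylate, 10 the 2-aryloxy enone, 11 bis(pinacolato)diboron, 12 the (R)-boronate, 13 the (R)-hydroxy ketone, 14 the target.

## The problem

The target 14 is an open-chain β-aryl ether dimer at the ketone oxidation level. Its three-carbon chain has C-α as an aryl ketone on ring A (4-hydroxy-3,5-dimethoxyphenyl), C-β carrying the 4-oxygen of ring B (a syringic acid unit), and C-γ as a primary alcohol. No ring has to be built; two symmetrical syringyl rings must be joined through C-α–C-β–C-γ and one aryl ether bond at C-β. The single stereocenter, C-β, is R by CIP analysis of the SMILES (OAr > C(=O)Ar > CH2OH > H). There is no second stereocenter from which it could be relayed, so its configuration must come from a catalyst or reagent. C-β lies between a ketone and an aryloxy group, so its proton is acidic and the centre will not survive base once set. The β-hydroxy ketone can also lose water to an enone or formaldehyde by retro-aldol cleavage, so everything after the stereo-defining event must be short and close to neutral. The free phenol and the carboxylic acid need masks that come off without base. The enabling feature is that C-β carries only a hydrogen besides its three heavy substituents and C-γ carries only oxygen. The target is therefore the formal anti-Markovnikov hydrate of the 2-aryloxy-1-arylprop-2-en-1-one 10, with C-γ as the enone terminus and C-β as the enolate carbon that needs only a proton.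

## Retrosynthesis

**14 to 13.** The two O–benzyl bonds (aryl ether on ring A, ester on ring B) are cut. Benzyl is preferred over a methyl ester or a silyl ether because both benzyl groups fall in one neutral hydrogenolysis, whereas saponification or fluoride would expose C-β to base. The precursor 13 is no simpler in skeleton but tolerates every earlier step. The forward reaction must remove benzyl groups faster than it touches the aryl ketone or the C-β–O bond.

**13 to 12.** The C-γ–O bond is traced back to a C-γ–B bond. Direct enantioselective hydration of an enone would be reversible and has no handle for asymmetric induction. Boron as a masked hydroxyl lets a metal-catalysed event set C-β. The forward oxidation acts at the non-stereogenic C-γ and only has to be run near neutral pH.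

**12 to 10 and 11.** The C-γ–B and C-β–H bonds are cut, which flattens the stereocenter into the achiral enone 10. The neighbouring cuts are less attractive for these reasons:
- Forming C-β–O by substitution with 5 on an enantiopure α-leaving-group ketone would run a basic displacement on a centre that racemises under those conditions.
- Forming C-β–C-γ asymmetrically would need an enantioselective aldol with 7.
- Forming C-α–C-β would require a coupling at a carbon with a β-oxygen.

Protonation installs the stereocenter last, with the smallest possible reagent, and under nearly neutral conditions. The forward reaction asks a chiral copper catalyst to control proton delivery to an acyclic enolate.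

**10 to 8, and 8 to 6 and 7.** The C=C bond comes from dehydration of the aldol 8, and the C-β–C-γ bond from hydroxymethylation of 6 with 7. Compound 8 is the racemate of 13, so the route deliberately erases the centre and rewrites it under catalyst control. This also supplies a racemic reference for the enantiomeric assay of 13. The forward reactions are a stoichiometry-controlled aldol and an elimination through a sulfonate.

**6 to 3 and 5.** The C-β–O(aryl) bond is cut, which divides the molecule into two syringyl halves of equal size. A phenacyl bromide is among the best substitution electrophiles, which offsets the two ortho methoxy groups on the phenol 5.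

**3 to 2 to 1, and 5 to 4.** The C–Br bond and the two benzyl–O bonds lead back to 1 and 4, both commercial. Benzylation before bromination keeps the phenol of 1 out of the halogenation. Selective esterification of 4 leaves the phenol free as the nucleophile.

## Roads not taken

**Alternative 1:** The cut is the C-α–C-β bond. Ring A would arrive as the S-2-pyridyl thioester A3 and the rest as the racemic N-hydroxyphthalimide ester A2. NiBr2·glyme (a divalent nickel precatalyst) with a chiral bis(oxazoline), reduced at a cathode against a sacrificial zinc anode, would couple them with loss of CO2 to the ketone A1.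
- Merits: the plan is convergent, enantioconvergent from a racemate, and makes the stereocenter together with the complete skeleton.
- Weak points: the radical at C-β carries the bulky 2,6-dimethoxyaryloxy group and a β-silyloxy group, so the alkylnickel intermediate has a β-elimination pathway that 10 does not offer. A2 needs its own multistep preparation, and three different protecting groups must be removed at the end.
- Comparison: the convergence is better than in the chosen plan, and enantioconvergent acylations of α-heteroatom radicals are arguably no further from precedent than the chosen key step. The chosen plan sets against this simple non-electrochemical chemistry up to 10, one protecting-group type, and a key substrate with no leaving group next to the reacting carbon.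

**Alternative 2:** The ketone is taken back to a carbinol and C-γ to an ester, so the key step forms the C-α–H bond. RuCl(p-cymene)(TsDPEN) (divalent ruthenium) with formic acid and triethylamine would reduce the racemic keto ester A5 under dynamic kinetic resolution to the syn hydroxy ester A4, fixing C-α and C-β together.
- Merits: this stereo-defining step has the strongest precedent of the four plans, and C-β equilibrates usefully in A5.
- Weak points: the C-α stereocenter is made only to be destroyed. The methyl ester must be reduced beside an aryl tert-butyl ester, the benzylic alcohol must be re-oxidised selectively in a 1,3-diol, and acid deprotection follows. That is at least four steps after the key step against two, and the labile ketone still appears at the end.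
- Comparison: alternative 2 is the safer choice for the asymmetric step. The chosen plan answers with step and redox economy, one stereocenter made and kept, and an independent fallback from 8.

**Alternative 3:** The cut is the C-β–O(aryl) bond. Pd2(dba)3 (zerovalent palladium) with an enantiopure N,N'-(trans-cyclohexane-1,2-diyl)bis(2-diphenylphosphinobenzamide) ligand would ionise the racemic vinyl epoxide A7. Phenol 5 would then attack the allyl terminus next to the alkoxide to give the allylic ether A6, and the alkene would be cleaved oxidatively to the ketone.
- Merits: the reaction class is known with phenols, and the stereocenter is created in a non-enolisable allylic ether that is configurationally secure. The chosen plan lacks this advantage.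
- Weak points: the nucleophile is a phenol with two ortho substituents and the central allyl carbon carries an aryl group, so branched selectivity and enantiocontrol are both extrapolations. A7 needs a separate synthesis. The 1,1-disubstituted alkene must be cleaved in the presence of two electron-rich rings.
- Comparison: the chosen plan reaches its key substrate faster and needs no oxidative cleavage. In alternative 3 the labile ketone still appears two steps from the end, so the handling problem is postponed and not removed.

Key step: step 7

Assumption: the sense of induction of the ferrocenyl bisphosphine on this substrate class cannot be predicted with confidence, so the ligand antipode that delivers R at C-β is used; both antipodes are commercial.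

## Route

Step 1
Reactants: 1 acetosyringone, 1-(4-hydroxy-3,5-dimethoxyphenyl)ethanone
Product: 2 1-(4-benzyloxy-3,5-dimethoxyphenyl)ethanone
Conditions: BnBr, K2CO3, DMF, 60 °C
Reagents that add atoms: benzyl bromide, BrCc1ccccc1
Why: Williamson ether synthesis; the phenoxide is the only competent nucleophile and carbonate does not enolise the methyl ketone productively.

Step 2
Reactants: 2 1-(4-benzyloxy-3,5-dimethoxyphenyl)ethanone
Product: 3 2-bromo-1-(4-benzyloxy-3,5-dimethoxyphenyl)ethanone
Conditions: CuBr2 (2.1 equiv), EtOAc/CHCl3 (1:1), reflux
Reagents that add atoms: copper dibromide (CuBr2), [Cu+2].[Br-].[Br-]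
Why: α-bromination of an aryl methyl ketone through its enol with copper dibromide; the heterogeneous reagent stops at the monobromide and spares the ring, whose free positions are ortho to the acyl group.

Step 3
Reactants: 4 syringic acid, 4-hydroxy-3,5-dimethoxybenzoic acid
Product: 5 benzyl syringate, benzyl 4-hydroxy-3,5-dimethoxybenzoate
Conditions: BnBr (1.05 equiv), KHCO3, DMF, 40 °C
Reagents that add atoms: benzyl bromide, BrCc1ccccc1
Why: O-alkylation of a carboxylate; hydrogencarbonate ionises the acid but not the hindered, much less acidic phenol, so the ester forms selectively.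

Step 4
Reactants: 3 2-bromo-1-(4-benzyloxy-3,5-dimethoxyphenyl)ethanone; 5 benzyl syringate
Product: 6 benzyl 4-[2-(4-benzyloxy-3,5-dimethoxyphenyl)-2-oxoethoxy]-3,5-dimethoxybenzoate
Conditions: K2CO3, acetone, reflux
Reagents that add atoms: none
Why: Williamson etherification of a phenacyl bromide (SN2), the standard assembly of β-aryl ether ketones; the high reactivity of the phenacyl halide compensates for the two ortho methoxy groups of the phenoxide.

Step 5
Reactants: 6 benzyl 4-[2-(4-benzyloxy-3,5-dimethoxyphenyl)-2-oxoethoxy]-3,5-dimethoxybenzoate; 7 formaldehyde (37% aqueous)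
Product: 8 racemic benzyl 4-{[1-(4-benzyloxy-3,5-dimethoxyphenyl)-3-hydroxy-1-oxopropan-2-yl]oxy}-3,5-dimethoxybenzoate
Conditions: 37% aq. HCHO (1.1 equiv), K2CO3 (0.5 equiv), 1,4-dioxane, rt
Reagents that add atoms: none
Why: crossed aldol hydroxymethylation of an α-aryloxy ketone, which is acidic enough for carbonate, with a non-enolisable aldehyde; limiting formaldehyde and reaction time holds the reaction at mono-addition, and the non-alcoholic solvent avoids transesterification.

Step 6
Reactants: 8 racemic benzyl 4-{[1-(4-benzyloxy-3,5-dimethoxyphenyl)-3-hydroxy-1-oxopropan-2-yl]oxy}-3,5-dimethoxybenzoate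
Product: 10 benzyl 4-{[3-(4-benzyloxy-3,5-dimethoxyphenyl)-3-oxoprop-1-en-2-yl]oxy}-3,5-dimethoxybenzoate, via the primary mesylate 9 (not isolated)
Conditions: MsCl (1.2 equiv), Et3N (3 equiv), CH2Cl2, 0 °C to rt
Reagents that add atoms: none
Why: O-sulfonylation of the primary alcohol followed by E1cB elimination, driven by the acidic C-β–H; the enone is used promptly because it is a reactive acceptor.

Step 7
Reactants: 10 benzyl 4-{[3-(4-benzyloxy-3,5-dimethoxyphenyl)-3-oxoprop-1-en-2-yl]oxy}-3,5-dimethoxybenzoate; 11 bis(pinacolato)diboron
Product: 12 benzyl 4-{[(2R)-1-(4-benzyloxy-3,5-dimethoxyphenyl)-1-oxo-3-(4,4,5,5-tetramethyl-1,3,2-dioxaborolan-2-yl)propan-2-yl]oxy}-3,5-dimethoxybenzoate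
Conditions: CuCl (5 mol %), NaOtBu (4 mol %), (R,Sp)- or (S,Rp)-1-[2-(diphenylphosphino)ferrocenyl]ethyldicyclohexylphosphine (6 mol %), MeOH (2 equiv), THF, −20 °C; pH 7 buffer quench
Reagents that add atoms: none
Why: Proposed new method: a phosphine-ligated copper boryl, generated from CuCl (monovalent copper), NaOtBu, the ligand and 11, should add across the C=C of 10 with boron on the unsubstituted C-γ and copper on C-β, and the α-cuprio ketone then rests as its oxygen-bound copper enolate. Methanol protonates C-β while the enolate is still held by the chiral copper fragment, which forms the C-β–H bond and the only stereocenter, and the copper methoxide left behind reacts with 11 to regenerate the boryl. The closest known reaction type is copper-boryl conjugate addition with enantioselective protonation of 2-substituted acrylic esters such as 2-amidoacrylates; 2-aryloxy aryl enones have not been used. No ring closes. The configuration at C-β is controlled by the ligand alone, since 10 has no stereogenic element, and the antipode that gives R is used. The step needs 1,4- rather than 1,2-addition, which the unhindered CH2 terminus and the doubly flanked carbonyl should secure. It needs one enolate geometry, which the s-cis enone (C=O and C–OAr dipoles opposed, bulky 2,6-dimethoxyaryloxy group turned away from the incoming boryl) should supply. It needs the acidic C-β–H of 12 to survive, for which NaOtBu is kept below the copper loading, the temperature low and the quench buffered.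

Step 8
Reactants: 12 benzyl 4-{[(2R)-1-(4-benzyloxy-3,5-dimethoxyphenyl)-1-oxo-3-(4,4,5,5-tetramethyl-1,3,2-dioxaborolan-2-yl)propan-2-yl]oxy}-3,5-dimethoxybenzoate
Product: 13 benzyl 4-{[(2R)-1-(4-benzyloxy-3,5-dimethoxyphenyl)-3-hydroxy-1-oxopropan-2-yl]oxy}-3,5-dimethoxybenzoate
Conditions: NaBO3·4H2O (3 equiv), THF/pH 7 phosphate buffer (1:1), 0 °C to rt
Reagents that add atoms: sodium perborate tetrahydrate (NaBO3·4H2O), O.O.O.O.[Na+].[O-]B1OO1
Why: oxidation of an alkylboronic ester by peroxoborate through a 1,2-shift of C-γ from boron to oxygen; C-γ is not stereogenic and C-β is not involved, and the buffered medium is chosen to avoid enolisation, retro-aldol cleavage and dehydration.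

Step 9
Reactants: 13 benzyl 4-{[(2R)-1-(4-benzyloxy-3,5-dimethoxyphenyl)-3-hydroxy-1-oxopropan-2-yl]oxy}-3,5-dimethoxybenzoate
Product: 14 4-{[(2R)-3-hydroxy-1-(4-hydroxy-3,5-dimethoxyphenyl)-1-oxopropan-2-yl]oxy}-3,5-dimethoxybenzoic acid
Conditions: H2 (1 atm), 10% Pd/C, EtOAc, rt
Reagents that add atoms: none
Why: catalytic hydrogenolysis of a benzyl aryl ether and a benzyl ester under neutral conditions that leave C-β untouched; the ketone on the electron-rich ring is reduced much more slowly, and the reaction is stopped after uptake of two equivalents of hydrogen.

## Compound list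

1 | acetosyringone, 1-(4-hydroxy-3,5-dimethoxyphenyl)ethanone | CC(=O)c1cc(OC)c(O)c(OC)c1 | starting material
2 | 1-(4-benzyloxy-3,5-dimethoxyphenyl)ethanone | CC(=O)c1cc(OC)c(OCc2ccccc2)c(OC)c1 | intermediate
3 | 2-bromo-1-(4-benzyloxy-3,5-dimethoxyphenyl)ethanone | BrCC(=O)c1cc(OC)c(OCc2ccccc2)c(OC)c1 | intermediate
4 | syringic acid, 4-hydroxy-3,5-dimethoxybenzoic acid | COc1cc(C(=O)O)cc(OC)c1O | starting material
5 | benzyl syringate, benzyl 4-hydroxy-3,5-dimethoxybenzoate | COc1cc(C(=O)OCc2ccccc2)cc(OC)c1O | intermediate
6 | benzyl 4-[2-(4-benzyloxy-3,5-dimethoxyphenyl)-2-oxoethoxy]-3,5-dimethoxybenzoate | COc1cc(C(=O)COc2c(OC)cc(C(=O)OCc3ccccc3)cc2OC)cc(OC)c1OCc1ccccc1 | intermediate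
7 | formaldehyde | C=O | starting material
8 | racemic benzyl 4-{[1-(4-benzyloxy-3,5-dimethoxyphenyl)-3-hydroxy-1-oxopropan-2-yl]oxy}-3,5-dimethoxybenzoate | COc1cc(C(=O)C(CO)Oc2c(OC)cc(C(=O)OCc3ccccc3)cc2OC)cc(OC)c1OCc1ccccc1 | intermediate
9 | racemic benzyl 4-{[1-(4-benzyloxy-3,5-dimethoxyphenyl)-3-(methanesulfonyloxy)-1-oxopropan-2-yl]oxy}-3,5-dimethoxybenzoate | COc1cc(C(=O)C(COS(C)(=O)=O)Oc2c(OC)cc(C(=O)OCc3ccccc3)cc2OC)cc(OC)c1OCc1ccccc1 | intermediate (not isolated)
10 | benzyl 4-{[3-(4-benzyloxy-3,5-dimethoxyphenyl)-3-oxoprop-1-en-2-yl]oxy}-3,5-dimethoxybenzoate | COc1cc(C(=O)C(=C)Oc2c(OC)cc(C(=O)OCc3ccccc3)cc2OC)cc(OC)c1OCc1ccccc1 | intermediate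
11 | bis(pinacolato)diboron | CC1(C)OB(OC1(C)C)B1OC(C)(C)C(C)(C)O1 | starting material
12 | benzyl 4-{[(2R)-1-(4-benzyloxy-3,5-dimethoxyphenyl)-1-oxo-3-(4,4,5,5-tetramethyl-1,3,2-dioxaborolan-2-yl)propan-2-yl]oxy}-3,5-dimethoxybenzoate | COc1cc(C(=O)[C@@H](CB2OC(C)(C)C(C)(C)O2)Oc2c(OC)cc(C(=O)OCc3ccccc3)cc2OC)cc(OC)c1OCc1ccccc1 | intermediate
13 | benzyl 4-{[(2R)-1-(4-benzyloxy-3,5-dimethoxyphenyl)-3-hydroxy-1-oxopropan-2-yl]oxy}-3,5-dimethoxybenzoate | COc1cc(C(=O)[C@@H](CO)Oc2c(OC)cc(C(=O)OCc3ccccc3)cc2OC)cc(OC)c1OCc1ccccc1 | intermediate
14 | 4-{[(2R)-3-hydroxy-1-(4-hydroxy-3,5-dimethoxyphenyl)-1-oxopropan-2-yl]oxy}-3,5-dimethoxybenzoic acid | COc1cc(C(=O)[C@@H](CO)Oc2c(OC)cc(C(=O)O)cc2OC)cc(OC)c1O | target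

## Step count and risk

Total steps: 9. Longest linear sequence: 8 steps (steps 1, 2, 4, 5, 6, 7, 8 and 9 from acetosyringone 1); step 3 is the one-step side branch from syringic acid 4.

**Step 7 (key step, proposed new method).**
- What may go wrong: poor enantioface discrimination in the protonation of an acyclic enolate; erosion of the new centre by re-enolisation of the product under the catalyst's alkoxide; competing conjugate addition of methanol to the very electrophilic enone.
- Fallback: the fallback leaves asymmetric catalysis and resolves the racemate that the route already makes. It sets out from 8, which is separated by preparative chromatography on a polysaccharide-derived chiral stationary phase with a neutral eluent. One enantiomer is 13, where the route is rejoined, so steps 6 to 8 are skipped. The other is benzyl 4-{[(2S)-1-(4-benzyloxy-3,5-dimethoxyphenyl)-3-hydroxy-1-oxopropan-2-yl]oxy}-3,5-dimethoxybenzoate F1. F1 is racemised back to 8 through its enol by brief exposure to a catalytic tertiary amine and resubmitted. The price is at most half of the material per pass and dependence on preparative chiral chromatography.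

**Step 8.**
- What may go wrong: even weakly basic peroxide may cause enolisation at C-β with loss of enantiopurity, retro-aldol loss of formaldehyde, β-elimination of the new hydroxyl, or Baeyer–Villiger-type attack on the electron-rich aryl ketone.
- Fallback: the fallback changes the boron species and the pH regime. It sets out from 12. KHF2 in aqueous methanol exchanges pinacol for fluoride to give potassium [(2R)-3-(4-benzyloxy-3,5-dimethoxyphenyl)-2-{4-[(benzyloxy)carbonyl]-2,6-dimethoxyphenoxy}-3-oxopropyl]trifluoroborate F2. Potassium peroxymonosulfate (KHSO5, used as the triple salt 2KHSO5·KHSO4·K2SO4) in aqueous acetone at 0 °C then oxidises F2 under weakly acidic conditions to 13, where the route is rejoined.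

**Step 5.**
- What may go wrong: over-reaction, since the mono-adduct still has an acidic C-β–H. This allows a second hydroxymethylation, premature loss of water to a polymerisable enone in the basic medium, or slow hydrolysis of the benzyl ester.
- Fallback: the fallback replaces the aldol/dehydration pair by a Mannich methylenation. It sets out from 6, which is heated with paraformaldehyde (the polymer of 7) and dimethylamine hydrochloride in 1,4-dioxane. This gives benzyl 4-{[1-(4-benzyloxy-3,5-dimethoxyphenyl)-3-(dimethylamino)-1-oxopropan-2-yl]oxy}-3,5-dimethoxybenzoate F3 as its hydrochloride. F3 loses dimethylamine on warming with mild base and returns to the route at 10, bypassing 8 and 9.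

**Step 9.**
- What may go wrong: over-reduction, either hydrogenation of the aryl ketone or hydrogenolytic cleavage of the ketone-activated C-β–O aryl ether. The hindered benzyl ether between two methoxy groups may react slowly and prolong exposure.
- Fallback: the fallback replaces reduction by Lewis-acid ionisation. It sets out from 13, which is treated with BCl3 and pentamethylbenzene as cation scavenger in CH2Cl2 at −78 °C. Both benzyl groups are removed and 14 is obtained directly after aqueous work-up. No new compound is made on the way (F0).

## Further compounds

F1 | step 7 | benzyl 4-{[(2S)-1-(4-benzyloxy-3,5-dimethoxyphenyl)-3-hydroxy-1-oxopropan-2-yl]oxy}-3,5-dimethoxybenzoate | COc1cc(C(=O)[C@H](CO)Oc2c(OC)cc(C(=O)OCc3ccccc3)cc2OC)cc(OC)c1OCc1ccccc1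
F2 | step 8 | potassium [(2R)-3-(4-benzyloxy-3,5-dimethoxyphenyl)-2-{4-[(benzyloxy)carbonyl]-2,6-dimethoxyphenoxy}-3-oxopropyl]trifluoroborate | [K+].COc1cc(C(=O)[C@@H](C[B-](F)(F)F)Oc2c(OC)cc(C(=O)OCc3ccccc3)cc2OC)cc(OC)c1OCc1ccccc1
F3 | step 5 | racemic benzyl 4-{[1-(4-benzyloxy-3,5-dimethoxyphenyl)-3-(dimethylamino)-1-oxopropan-2-yl]oxy}-3,5-dimethoxybenzoate | COc1cc(C(=O)C(CN(C)C)Oc2c(OC)cc(C(=O)OCc3ccccc3)cc2OC)cc(OC)c1OCc1ccccc1
F0 | step 9 | none | none
A1 | alternative 1 | tert-butyl 4-{[(2R)-1-(4-benzyloxy-3,5-dimethoxyphenyl)-3-(tert-butyldimethylsilyloxy)-1-oxopropan-2-yl]oxy}-3,5-dimethoxybenzoate | COc1cc(C(=O)[C@@H](CO[Si](C)(C)C(C)(C)C)Oc2c(OC)cc(C(=O)OC(C)(C)C)cc2OC)cc(OC)c1OCc1ccccc1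
A2 | alternative 1 | racemic 1,3-dioxoisoindolin-2-yl 2-[4-(tert-butoxycarbonyl)-2,6-dimethoxyphenoxy]-3-(tert-butyldimethylsilyloxy)propanoate | COc1cc(C(=O)OC(C)(C)C)cc(OC)c1OC(CO[Si](C)(C)C(C)(C)C)C(=O)ON1C(=O)c2ccccc2C1=O
A3 | alternative 1 | S-(pyridin-2-yl) 4-benzyloxy-3,5-dimethoxybenzenecarbothioate | COc1cc(C(=O)Sc2ccccn2)cc(OC)c1OCc1ccccc1
A4 | alternative 2 | methyl (2S,3R)-3-(4-benzyloxy-3,5-dimethoxyphenyl)-3-hydroxy-2-[4-(tert-butoxycarbonyl)-2,6-dimethoxyphenoxy]propanoate (syn) | COc1cc([C@@H](O)[C@@H](C(=O)OC)Oc2c(OC)cc(C(=O)OC(C)(C)C)cc2OC)cc(OC)c1OCc1ccccc1
A5 | alternative 2 | racemic methyl 3-(4-benzyloxy-3,5-dimethoxyphenyl)-2-[4-(tert-butoxycarbonyl)-2,6-dimethoxyphenoxy]-3-oxopropanoate | COc1cc(C(=O)C(C(=O)OC)Oc2c(OC)cc(C(=O)OC(C)(C)C)cc2OC)cc(OC)c1OCc1ccccc1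
A6 | alternative 3 | benzyl 4-{[(2S)-3-(4-benzyloxy-3,5-dimethoxyphenyl)-1-hydroxybut-3-en-2-yl]oxy}-3,5-dimethoxybenzoate | C=C(c1cc(OC)c(OCc2ccccc2)c(OC)c1)[C@@H](CO)Oc1c(OC)cc(C(=O)OCc2ccccc2)cc1OC
A7 | alternative 3 | racemic 2-[1-(4-benzyloxy-3,5-dimethoxyphenyl)ethenyl]oxirane | C=C(C1CO1)c1cc(OC)c(OCc2ccccc2)c(OC)c1
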